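**Retrosynthetic overview**
1. Target 27 ⇐ C7 carbamoylation and desilylation of macrolactam 24. The 19-membered ring is the only ring made and is closed last, by intramolecular Goldberg N-arylation (aryl C–N bond) of bromo-amide 23; the benzene ring is bought.
2. 23 ⇐ B-alkyl Suzuki–Miyaura coupling (C3–C4 bond) of dienol 18 with iodoacrylamide 21, which brings C1–C3 and the 2E alkene.
3. 18 ⇐ two Brown (Z)-crotylborations (C6–C7 and C10–C11 bonds; C6, C7, C10, C11 centres) around an ozonolysis/Wittig pair (8E alkene), from α-methoxy aldehyde 9.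
4. 9 ⇐ new CuH/Pd hydroarylation (C15–aryl bond and C14 centre) of alkene 6 with dibromide 2; 6 ⇐ (S)-glycidyl trityl ether 3 (C12 centre) + isopropenyl Grignard 4.

Atom labels C1–C15 follow the ansa chain: C1 = amide carbonyl, C7 = carbamate carbon, C15 = benzylic CH2.
Assumption: the ligand hand in step 4, (R)-DTBM-SEGPHOS, is assigned by analogy with related CuH additions and must be confirmed on the first run (both hands are sold); (E)-3-iodo-2-methylacrylic acid 19 is taken as a catalogue compound.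

**Route**

Step 1
Reactants: 1 3,5-dibromophenol
Product: 2 (3,5-dibromophenoxy)triisopropylsilane
Conditions: TIPSCl, imidazole, DMF, rt
Reagents that add atoms: triisopropylsilyl chloride, CC(C)[Si](Cl)(C(C)C)C(C)C
Why: Imidazole-promoted O-silylation gives a hindered aryl silyl ether that tolerates the acidic, oxidative and mildly basic steps ahead and is removed only by fluoride at the end; no stereocentre is involved.

Step 2
Reactants: 3 (S)-glycidyl trityl ether; 4 isopropenylmagnesium bromide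
Product: 5 (2S)-4-methyl-1-(trityloxy)pent-4-en-2-ol
Conditions: CuI (10 mol %), THF, −40 → 0 °C; H2O/NH4Cl work-up
Reagents that add atoms: none
Why: Copper-catalysed Grignard opening of a terminal epoxide is an SN2 attack at the unsubstituted CH2, so the C–O bond of the bought (S) centre is untouched and becomes C12.

Step 3
Reactants: 5 (2S)-4-methyl-1-(trityloxy)pent-4-en-2-ol
Product: 6 (2S)-2-methoxy-4-methylpent-4-en-1-yl trityl ether
Conditions: NaH, MeI, THF, 0 °C → rt
Reagents that add atoms: iodomethane, CI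
Why: Williamson etherification installs the C12 methyl ether; the trityl ether cannot migrate or cleave under NaH and the stereocentre is not touched.

Step 4
Reactants: 6 (2S)-2-methoxy-4-methylpent-4-en-1-yl trityl ether; 2 (3,5-dibromophenoxy)triisopropylsilane (3 equiv, excess recovered)
Product: 7 (2S,4R)-5-[3-bromo-5-(triisopropylsilyloxy)phenyl]-2-methoxy-4-methylpentyl trityl ether
Conditions: Cu(OAc)2 (5 mol %), (R)-DTBM-SEGPHOS (5.5 mol %), [Pd(cinnamyl)Cl]2 (2.5 mol %), BrettPhos (5.5 mol %), MePh2SiH (2.5 equiv), NaOSiMe3 (2 equiv), THF, 45 °C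
Reagents that add atoms: none
Why: Proposed new method: a dual CuH/Pd anti-Markovnikov hydroarylation of an unactivated 1,1-dialkyl alkene that sets a β-stereocentre under ligand control and stops at mono-arylation of a dibromoarene; the bisphosphine–CuH formed from Cu(OAc)2 and the silane adds across C14=C15 with copper on the terminal carbon, so the face of hydride delivery fixes C14 as R (C12 is too remote to override the ligand), the primary alkylcopper carries no stereocentre at the metal-bearing carbon and transmetalates to the BrettPhos aryl bromide complex of divalent palladium formed by oxidative addition of 2 to zerovalent palladium, and reductive elimination from the bulky biarylphosphine complex should outrun β-hydride elimination, while NaOSiMe3 and silane turn CuBr back into CuH and the threefold excess of symmetrical 2 keeps the second C–Br bond for step 14; the closest known reaction types are CuH-catalysed enantioselective anti-Markovnikov hydroamination and hydroboration of 1,1-disubstituted alkenes and CuH/Pd dual-catalytic hydroarylation of styrenes and monosubstituted alkenes.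

Step 5
Reactants: 7 (2S,4R)-5-[3-bromo-5-(triisopropylsilyloxy)phenyl]-2-methoxy-4-methylpentyl trityl ether
Product: 8 (2S,4R)-5-[3-bromo-5-(triisopropylsilyloxy)phenyl]-2-methoxy-4-methylpentan-1-ol
Conditions: p-TsOH·H2O (10 mol %), MeOH/CH2Cl2 1:1, rt
Reagents that add atoms: none
Why: Acid-catalysed solvolysis of the trityl ether (SN1, trityl cation trapped by methanol) frees the primary alcohol while the aryl TIPS ether, aryl bromide and methyl ether are stable to brief mild acid.

Step 6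
Reactants: 8 (2S,4R)-5-[3-bromo-5-(triisopropylsilyloxy)phenyl]-2-methoxy-4-methylpentan-1-ol
Product: 9 (2S,4R)-5-[3-bromo-5-(triisopropylsilyloxy)phenyl]-2-methoxy-4-methylpentanal
Conditions: Dess–Martin periodinane, CH2Cl2, 0 °C → rt; used crude at once
Reagents that add atoms: none
Why: Dess–Martin oxidation is fast and non-basic, so the epimerisable α-methoxy aldehyde keeps its C12 configuration.

Step 7
Reactants: 9 (2S,4R)-5-[3-bromo-5-(triisopropylsilyloxy)phenyl]-2-methoxy-4-methylpentanal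
Product: 11 (3S,4R,5S,7R)-8-[3-bromo-5-(triisopropylsilyloxy)phenyl]-5-methoxy-3,7-dimethyloct-1-en-4-ol, via diisopinocampheylborinate ester 10 (not isolated)
Conditions: (Z)-but-2-ene, KOt-Bu, n-BuLi, THF, −78 → −45 °C; (+)-Ipc2BOMe then BF3·OEt2, −78 °C; 9, −78 °C; NaBO3·4H2O, THF/H2O, rt
Reagents that add atoms: (Z)-crotyldiisopinocampheylborane made in the flask from (Z)-but-2-ene and (+)-Ipc2BOMe, C/C=C\CB([C@H]1C[C@H]2C[C@@H]([C@@H]1C)C2(C)C)[C@H]1C[C@H]2C[C@@H]([C@@H]1C)C2(C)C
Why: Brown asymmetric crotylboration through a closed Zimmerman–Traxler chair turns the Z-crotyl geometry into the 10,11-syn relationship, and the isopinocampheyl groups of the (−)-α-pinene series direct attack to the re face of the aldehyde (C11 = R, C10 = S), which is also the Felkin–Anh/Cornforth face of the α-methoxy aldehyde (matched pair, 11,12-anti).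

Step 8
Reactants: 11 (3S,4R,5S,7R)-8-[3-bromo-5-(triisopropylsilyloxy)phenyl]-5-methoxy-3,7-dimethyloct-1-en-4-ol
Product: 12 (3S,4R,5S,7R)-8-[3-bromo-5-(triisopropylsilyloxy)phenyl]-4-(tert-butyldimethylsilyloxy)-5-methoxy-3,7-dimethyloct-1-ene
Conditions: TBSOTf, 2,6-lutidine, CH2Cl2, −78 → 0 °C
Reagents that add atoms: tert-butyldimethylsilyl triflate, CC(C)(C)[Si](C)(C)OS(=O)(=O)C(F)(F)F
Why: Silyl triflate silylation protects the hindered C11 alcohol so that the C7 alcohol made later is the only free hydroxyl at the carbamoylation stage.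

Step 9
Reactants: 12 (3S,4R,5S,7R)-8-[3-bromo-5-(triisopropylsilyloxy)phenyl]-4-(tert-butyldimethylsilyloxy)-5-methoxy-3,7-dimethyloct-1-ene
Product: 14 (2R,3R,4S,6R)-7-[3-bromo-5-(triisopropylsilyloxy)phenyl]-3-(tert-butyldimethylsilyloxy)-4-methoxy-2,6-dimethylheptanal, via ozonide 13 (not isolated)
Conditions: O3, CH2Cl2, −78 °C (stopped at first excess); PPh3, −78 °C → rt
Reagents that add atoms: ozone, [O-][O+]=O
Why: Ozonolysis with reductive work-up (Criegee mechanism) cleaves the only alkene present to the C9 aldehyde under neutral conditions that do not epimerise C10 (the descriptor changes to 2R only because the priorities change).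

Step 10
Reactants: 14 (2R,3R,4S,6R)-7-[3-bromo-5-(triisopropylsilyloxy)phenyl]-3-(tert-butyldimethylsilyloxy)-4-methoxy-2,6-dimethylheptanal; 15 2-(triphenylphosphoranylidene)propanal
Product: 16 (2E,4S,5R,6S,8R)-9-[3-bromo-5-(triisopropylsilyloxy)phenyl]-5-(tert-butyldimethylsilyloxy)-6-methoxy-2,4,8-trimethylnon-2-enal
Conditions: toluene, 90 °C
Reagents that add atoms: none
Why: Wittig olefination with the stabilised α-methyl formyl ylide gives the E trisubstituted enal (C8=C9) directly under base-free conditions, so the C7 aldehyde is in hand without redox adjustment.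

Step 11
Reactants: 16 (2E,4S,5R,6S,8R)-9-[3-bromo-5-(triisopropylsilyloxy)phenyl]-5-(tert-butyldimethylsilyloxy)-6-methoxy-2,4,8-trimethylnon-2-enal
Product: 18 (3S,4R,5E,7S,8R,9S,11R)-12-[3-bromo-5-(triisopropylsilyloxy)phenyl]-8-(tert-butyldimethylsilyloxy)-9-methoxy-3,5,7,11-tetramethyldodeca-1,5-dien-4-ol, via diisopinocampheylborinate ester 17 (not isolated)
Conditions: (Z)-but-2-ene, KOt-Bu, n-BuLi, THF, −78 → −45 °C; (+)-Ipc2BOMe then BF3·OEt2, −78 °C; 16, −78 °C; NaBO3·4H2O, THF/H2O, rt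
Reagents that add atoms: (Z)-crotyldiisopinocampheylborane made in the flask from (Z)-but-2-ene and (+)-Ipc2BOMe, C/C=C\CB([C@H]1C[C@H]2C[C@@H]([C@@H]1C)C2(C)C)[C@H]1C[C@H]2C[C@@H]([C@@H]1C)C2(C)C
Why: A second Brown (Z)-crotylboration adds 1,2 to the enal under reagent control (the nearest stereocentre, C10, is γ to the carbonyl), the chair transition state giving 6,7-syn and re-face attack giving C7 = R and C6 = S, and it leaves the terminal vinyl group needed for step 13.

Step 12
Reactants: 19 (E)-3-iodo-2-methylprop-2-enoic acid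
Product: 21 (E)-3-iodo-2-methylprop-2-enamide, via acid chloride 20 (not isolated)
Conditions: (COCl)2, DMF (cat.), CH2Cl2, 0 °C → rt, concentrate; NH3 (0.5 M in dioxane), THF, 0 °C
Reagents that add atoms: ammonia, N
Why: Acid chloride formation and ammonolysis at 0 °C is faster than addition–elimination at the β-iodide, so the E vinyl iodide is kept.

Step 13
Reactants: 18 (3S,4R,5E,7S,8R,9S,11R)-12-[3-bromo-5-(triisopropylsilyloxy)phenyl]-8-(tert-butyldimethylsilyloxy)-9-methoxy-3,5,7,11-tetramethyldodeca-1,5-dien-4-ol; 21 (E)-3-iodo-2-methylprop-2-enamide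
Product: 23 (2E,6S,7R,8E,10S,11R,12S,14R)-15-[3-bromo-5-(triisopropylsilyloxy)phenyl]-11-(tert-butyldimethylsilyloxy)-7-hydroxy-12-methoxy-2,6,8,10,14-pentamethylpentadeca-2,8-dienamide, via alkyl-9-BBN borane 22 (not isolated)
Conditions: 9-BBN (3 equiv), THF, rt; then 21, Pd(dppf)Cl2·CH2Cl2 (10 mol %), AsPh3 (10 mol %), Cs2CO3, DMF/H2O, rt
Reagents that add atoms: none
Why: 9-BBN hydroborates only the monosubstituted alkene (boron on C4) and the B-alkyl Suzuki–Miyaura coupling proceeds with retention of the E vinyl iodide geometry, oxidative addition to the β-iodo enamide at room temperature being far faster than to the aryl bromide.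

Step 14
Reactants: 23 (2E,6S,7R,8E,10S,11R,12S,14R)-15-[3-bromo-5-(triisopropylsilyloxy)phenyl]-11-(tert-butyldimethylsilyloxy)-7-hydroxy-12-methoxy-2,6,8,10,14-pentamethylpentadeca-2,8-dienamide
Product: 24 19-membered macrolactam (2E,6S,7R,8E,10S,11R,12S,14R) with 7-OH free, 11-O-TBS, 12-OMe and the phenol as TIPS ether
Conditions: CuI (50 mol %), N,N'-dimethylethylenediamine (1 equiv), K2CO3 (3 equiv), toluene (2 mM), 100 °C
Reagents that add atoms: none
Why: Intramolecular Goldberg amidation (copper/diamine N-arylation of a primary amide by an aryl bromide) at high dilution closes the ring on an unhindered meta-substituted arene, the amide nitrogen being far more reactive than the free secondary alcohol under these conditions; no stereocentre is touched.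

Step 15
Reactants: 24 19-membered macrolactam with 7-OH free
Product: 26 7-O-carbamoyl macrolactam with 11-O-TBS and the phenol as TIPS ether, via N-trichloroacetyl carbamate 25 (not isolated)
Conditions: Cl3CC(O)NCO, CH2Cl2, −20 °C; neutral Al2O3, rt
Reagents that add atoms: trichloroacetyl isocyanate, O=C=NC(=O)C(Cl)(Cl)Cl
Why: Addition of the only free hydroxyl (C7) to the highly electrophilic acyl isocyanate, followed by hydrolysis of the trichloroacetyl imide on alumina, gives the primary carbamate with retention at C7 and without disturbing the silyl ethers.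

Step 16
Reactants: 26 7-O-carbamoyl macrolactam with 11-O-TBS and the phenol as TIPS ether
Product: 27 CNP0247621.1 (target)
Conditions: HF·pyridine, pyridine, THF, 0 °C → rt
Reagents that add atoms: none
Why: Buffered fluoride desilylation (Si–F bond formation) removes the aryl TIPS and secondary TBS ethers under conditions that spare the allylic carbamate, the enamide and all stereocentres.

**Compound list**

1 | 3,5-dibromophenol | Oc1cc(Br)cc(Br)c1 | starting material
2 | (3,5-dibromophenoxy)triisopropylsilane | CC(C)[Si](Oc1cc(Br)cc(Br)c1)(C(C)C)C(C)C | intermediate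
3 | (S)-glycidyl trityl ether, (2S)-2-(trityloxymethyl)oxirane | C1O[C@@H]1COC(c2ccccc2)(c2ccccc2)c2ccccc2 | starting material
4 | isopropenylmagnesium bromide | CC(=C)[Mg]Br | starting material
5 | (2S)-4-methyl-1-(trityloxy)pent-4-en-2-ol | O[C@@H](CC(C)=C)COC(c1ccccc1)(c1ccccc1)c1ccccc1 | intermediate
6 | (2S)-2-methoxy-4-methylpent-4-en-1-yl trityl ether | CO[C@@H](CC(C)=C)COC(c1ccccc1)(c1ccccc1)c1ccccc1 | intermediate
7 | (2S,4R)-5-[3-bromo-5-(triisopropylsilyloxy)phenyl]-2-methoxy-4-methylpentyl trityl ether | CO[C@@H](C[C@H](C)Cc1cc(Br)cc(O[Si](C(C)C)(C(C)C)C(C)C)c1)COC(c1ccccc1)(c1ccccc1)c1ccccc1 | intermediate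
8 | (2S,4R)-5-[3-bromo-5-(triisopropylsilyloxy)phenyl]-2-methoxy-4-methylpentan-1-ol | CO[C@@H](C[C@H](C)Cc1cc(Br)cc(O[Si](C(C)C)(C(C)C)C(C)C)c1)CO | intermediate
9 | (2S,4R)-5-[3-bromo-5-(triisopropylsilyloxy)phenyl]-2-methoxy-4-methylpentanal | CO[C@@H](C[C@H](C)Cc1cc(Br)cc(O[Si](C(C)C)(C(C)C)C(C)C)c1)C=O | intermediate
10 | diisopinocampheylborinate ester of alcohol 11 (O–B(Ipc)2 on C11; not isolated) | C=C[C@H](C)[C@@H](OB([C@H]1C[C@H]2C[C@@H]([C@@H]1C)C2(C)C)[C@H]1C[C@H]2C[C@@H]([C@@H]1C)C2(C)C)[C@@H](OC)C[C@H](C)Cc1cc(Br)cc(O[Si](C(C)C)(C(C)C)C(C)C)c1 | intermediate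
11 | (3S,4R,5S,7R)-8-[3-bromo-5-(triisopropylsilyloxy)phenyl]-5-methoxy-3,7-dimethyloct-1-en-4-ol | C=C[C@H](C)[C@@H](O)[C@@H](OC)C[C@H](C)Cc1cc(Br)cc(O[Si](C(C)C)(C(C)C)C(C)C)c1 | intermediate
12 | (3S,4R,5S,7R)-8-[3-bromo-5-(triisopropylsilyloxy)phenyl]-4-(tert-butyldimethylsilyloxy)-5-methoxy-3,7-dimethyloct-1-ene | C=C[C@H](C)[C@@H](O[Si](C)(C)C(C)(C)C)[C@@H](OC)C[C@H](C)Cc1cc(Br)cc(O[Si](C(C)C)(C(C)C)C(C)C)c1 | intermediate
13 | ozonide (3-substituted 1,2,4-trioxolane, ring carbon unassigned) of alkene 12 (not isolated) | C1OC(OO1)[C@H](C)[C@@H](O[Si](C)(C)C(C)(C)C)[C@@H](OC)C[C@H](C)Cc1cc(Br)cc(O[Si](C(C)C)(C(C)C)C(C)C)c1 | intermediate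
14 | (2R,3R,4S,6R)-7-[3-bromo-5-(triisopropylsilyloxy)phenyl]-3-(tert-butyldimethylsilyloxy)-4-methoxy-2,6-dimethylheptanal | O=C[C@H](C)[C@@H](O[Si](C)(C)C(C)(C)C)[C@@H](OC)C[C@H](C)Cc1cc(Br)cc(O[Si](C(C)C)(C(C)C)C(C)C)c1 | intermediate
15 | 2-(triphenylphosphoranylidene)propanal | CC(C=O)=P(c1ccccc1)(c1ccccc1)c1ccccc1 | starting material
16 | (2E,4S,5R,6S,8R)-9-[3-bromo-5-(triisopropylsilyloxy)phenyl]-5-(tert-butyldimethylsilyloxy)-6-methoxy-2,4,8-trimethylnon-2-enal | O=C/C(C)=C/[C@H](C)[C@@H](O[Si](C)(C)C(C)(C)C)[C@@H](OC)C[C@H](C)Cc1cc(Br)cc(O[Si](C(C)C)(C(C)C)C(C)C)c1 | intermediate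
17 | diisopinocampheylborinate ester of alcohol 18 (O–B(Ipc)2 on C7; not isolated) | C=C[C@H](C)[C@@H](OB([C@H]1C[C@H]2C[C@@H]([C@@H]1C)C2(C)C)[C@H]1C[C@H]2C[C@@H]([C@@H]1C)C2(C)C)/C(C)=C/[C@H](C)[C@@H](O[Si](C)(C)C(C)(C)C)[C@@H](OC)C[C@H](C)Cc1cc(Br)cc(O[Si](C(C)C)(C(C)C)C(C)C)c1 | intermediate
18 | (3S,4R,5E,7S,8R,9S,11R)-12-[3-bromo-5-(triisopropylsilyloxy)phenyl]-8-(tert-butyldimethylsilyloxy)-9-methoxy-3,5,7,11-tetramethyldodeca-1,5-dien-4-ol | C=C[C@H](C)[C@@H](O)/C(C)=C/[C@H](C)[C@@H](O[Si](C)(C)C(C)(C)C)[C@@H](OC)C[C@H](C)Cc1cc(Br)cc(O[Si](C(C)C)(C(C)C)C(C)C)c1 | intermediate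
19 | (E)-3-iodo-2-methylprop-2-enoic acid | OC(=O)/C(C)=C/I | starting material
20 | (E)-3-iodo-2-methylprop-2-enoyl chloride (not isolated) | ClC(=O)/C(C)=C/I | intermediate
21 | (E)-3-iodo-2-methylprop-2-enamide | NC(=O)/C(C)=C/I | intermediate
22 | 9-[(3S,4R,5E,7S,8R,9S,11R)-12-[3-bromo-5-(triisopropylsilyloxy)phenyl]-8-(tert-butyldimethylsilyloxy)-4-hydroxy-9-methoxy-3,5,7,11-tetramethyldodec-5-en-1-yl]-9-borabicyclo[3.3.1]nonane (not isolated) | B1(C2CCCC1CCC2)CC[C@H](C)[C@@H](O)/C(C)=C/[C@H](C)[C@@H](O[Si](C)(C)C(C)(C)C)[C@@H](OC)C[C@H](C)Cc1cc(Br)cc(O[Si](C(C)C)(C(C)C)C(C)C)c1 | intermediate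
23 | (2E,6S,7R,8E,10S,11R,12S,14R)-15-[3-bromo-5-(triisopropylsilyloxy)phenyl]-11-(tert-butyldimethylsilyloxy)-7-hydroxy-12-methoxy-2,6,8,10,14-pentamethylpentadeca-2,8-dienamide | NC(=O)/C(C)=C/CC[C@H](C)[C@@H](O)/C(C)=C/[C@H](C)[C@@H](O[Si](C)(C)C(C)(C)C)[C@@H](OC)C[C@H](C)Cc1cc(Br)cc(O[Si](C(C)C)(C(C)C)C(C)C)c1 | intermediate
24 | 19-membered macrolactam (2E,6S,7R,8E,10S,11R,12S,14R): anilide N on the arene, 7-OH free, 11-O-TBS, 12-OMe, phenol as TIPS ether | CO[C@H]1C[C@H](C)Cc2cc(O[Si](C(C)C)(C(C)C)C(C)C)cc(c2)NC(=O)/C(C)=C/CC[C@H](C)[C@@H](O)/C(C)=C/[C@H](C)[C@H]1O[Si](C)(C)C(C)(C)C | intermediate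
25 | 7-O-(N-trichloroacetylcarbamoyl) derivative of macrolactam 24 (not isolated) | CO[C@H]1C[C@H](C)Cc2cc(O[Si](C(C)C)(C(C)C)C(C)C)cc(c2)NC(=O)/C(C)=C/CC[C@H](C)[C@@H](OC(=O)NC(=O)C(Cl)(Cl)Cl)/C(C)=C/[C@H](C)[C@H]1O[Si](C)(C)C(C)(C)C | intermediate
26 | 7-O-carbamoyl macrolactam with 11-O-TBS and phenol TIPS ether | CO[C@H]1C[C@H](C)Cc2cc(O[Si](C(C)C)(C(C)C)C(C)C)cc(c2)NC(=O)/C(C)=C/CC[C@H](C)[C@@H](OC(N)=O)/C(C)=C/[C@H](C)[C@H]1O[Si](C)(C)C(C)(C)C | intermediate
27 | CNP0247621.1: (2E,6S,7R,8E,10S,11R,12S,14R) 19-membered macrolactam with 7-O-carbamoyl, 11-OH, 12-OMe, methyls on C2, C6, C8, C10, C14 and free phenol | CO[C@H]1C[C@H](C)Cc2cc(O)cc(c2)NC(=O)/C(C)=C/CC[C@H](C)[C@@H](OC(N)=O)/C(C)=C/[C@H](C)[C@H]1O | target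

**Totals and risks**

Total step count: 16. Longest linear sequence: 14 steps (3 → 27 through steps 2–11 and 13–16).

Most likely to fail, 1: step 4 (the proposed new hydroarylation). The palladium half is the weak point: β-hydride elimination from the β-branched alkylpalladium, reduction of the aryl bromide, or double arylation of 2. The CH3/CH2R face discrimination at C14 could also be modest. The known-chemistry fallback sets out from 6 and comes back at 7. Copper-catalysed enantioselective hydroboration of 6 (CuCl, (R)-DTBM-SEGPHOS, KOt-Bu, pinacolborane, toluene, rt; a known reaction class for 1,1-disubstituted alkenes) gives 2-[(2R,4S)-4-methoxy-2-methyl-5-(trityloxy)pentyl]-4,4,5,5-tetramethyl-1,3,2-dioxaborolane F1. F1 is isolable, so the C14 ratio can be measured and upgraded before the carbon–carbon bond is made. Suzuki–Miyaura coupling of F1 with excess 2 (Pd(OAc)2, RuPhos, K3PO4, toluene/H2O, 80 °C) then gives 7. This fallback separates the stereo-setting step from the C–C coupling but still relies on CuH face selectivity.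

Most likely to fail, 2: step 13 (B-alkyl Suzuki–Miyaura). The free C7 hydroxyl consumes borane, the primary amide partner is base-sensitive, and the aryl bromide must stay untouched by palladium. The fallback sets out from 18 and comes back at 23 without boron or palladium. Linear-selective hydroformylation of the terminal alkene (Rh(acac)(CO)2, BiPhePhos, CO/H2 1:1, 10 bar, toluene, 60 °C) gives (4S,5R,6E,8S,9R,10S,12R)-13-[3-bromo-5-(triisopropylsilyloxy)phenyl]-9-(tert-butyldimethylsilyloxy)-5-hydroxy-10-methoxy-4,6,8,12-tetramethyltridec-6-enal F2, which rests mainly as its six-membered lactol. Wittig reaction of F2 with methyl 2-(triphenylphosphoranylidene)propanoate (toluene, 80 °C) gives methyl (2E,6S,7R,8E,10S,11R,12S,14R)-15-[3-bromo-5-(triisopropylsilyloxy)phenyl]-11-(tert-butyldimethylsilyloxy)-7-hydroxy-12-methoxy-2,6,8,10,14-pentamethylpentadeca-2,8-dienoate F3. Weinreb aminolysis of F3 (Me3Al, NH4Cl, toluene, 50 °C) gives 23.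

Most likely to fail, 3: step 14 (Goldberg macrocyclisation). Oligomerisation or slow closure of the 19-membered ring could dominate. The fallback sets out from 18 and comes back at 24, making the aryl C–N bond intermolecularly and closing the ring through the C3–C4 bond instead. Intermolecular Goldberg coupling of 18 with tert-butyl carbamate (CuI, N,N'-dimethylethylenediamine, K2CO3, toluene, 100 °C) gives the N-Boc aniline corresponding to 18 with NHBoc in place of Br, F4. Boc removal (TMSOTf, 2,6-lutidine, CH2Cl2, 0 °C; then MeOH) gives the aniline corresponding to 18 with NH2 in place of Br, F5. Acylation of F5 with acid chloride 20 (pyridine, CH2Cl2, −20 °C; the aniline reacts ahead of the hindered C7 alcohol) gives the N-aryl (E)-3-iodo-2-methylacrylamide F6. Hydroboration of the terminal alkene of F6 (9-BBN, THF, rt) gives the alkyl-9-BBN borane F7. Intramolecular B-alkyl Suzuki–Miyaura coupling of F7 at high dilution (Pd(dppf)Cl2·CH2Cl2, AsPh3, Cs2CO3, DMF/THF/H2O, 1 mM, rt → 50 °C) gives 24.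

**Further compounds**

F1 | step 4 | 2-[(2R,4S)-4-methoxy-2-methyl-5-(trityloxy)pentyl]-4,4,5,5-tetramethyl-1,3,2-dioxaborolane | CO[C@@H](C[C@H](C)CB1OC(C)(C)C(C)(C)O1)COC(c1ccccc1)(c1ccccc1)c1ccccc1
F2 | step 13 | (4S,5R,6E,8S,9R,10S,12R)-13-[3-bromo-5-(triisopropylsilyloxy)phenyl]-9-(tert-butyldimethylsilyloxy)-5-hydroxy-10-methoxy-4,6,8,12-tetramethyltridec-6-enal (open form of the lactol) | O=CCC[C@H](C)[C@@H](O)/C(C)=C/[C@H](C)[C@@H](O[Si](C)(C)C(C)(C)C)[C@@H](OC)C[C@H](C)Cc1cc(Br)cc(O[Si](C(C)C)(C(C)C)C(C)C)c1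
F3 | step 13 | methyl (2E,6S,7R,8E,10S,11R,12S,14R)-15-[3-bromo-5-(triisopropylsilyloxy)phenyl]-11-(tert-butyldimethylsilyloxy)-7-hydroxy-12-methoxy-2,6,8,10,14-pentamethylpentadeca-2,8-dienoate | COC(=O)/C(C)=C/CC[C@H](C)[C@@H](O)/C(C)=C/[C@H](C)[C@@H](O[Si](C)(C)C(C)(C)C)[C@@H](OC)C[C@H](C)Cc1cc(Br)cc(O[Si](C(C)C)(C(C)C)C(C)C)c1
F4 | step 14 | N-Boc aniline corresponding to 18 with NHBoc in place of Br | C=C[C@H](C)[C@@H](O)/C(C)=C/[C@H](C)[C@@H](O[Si](C)(C)C(C)(C)C)[C@@H](OC)C[C@H](C)Cc1cc(NC(=O)OC(C)(C)C)cc(O[Si](C(C)C)(C(C)C)C(C)C)c1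
F5 | step 14 | aniline corresponding to 18 with NH2 in place of Br | C=C[C@H](C)[C@@H](O)/C(C)=C/[C@H](C)[C@@H](O[Si](C)(C)C(C)(C)C)[C@@H](OC)C[C@H](C)Cc1cc(N)cc(O[Si](C(C)C)(C(C)C)C(C)C)c1
F6 | step 14 | N-aryl (E)-3-iodo-2-methylacrylamide of aniline F5 | C=C[C@H](C)[C@@H](O)/C(C)=C/[C@H](C)[C@@H](O[Si](C)(C)C(C)(C)C)[C@@H](OC)C[C@H](C)Cc1cc(NC(=O)/C(C)=C/I)cc(O[Si](C(C)C)(C(C)C)C(C)C)c1
F7 | step 14 | alkyl-9-BBN borane from hydroboration of the terminal alkene of F6 | B1(C2CCCC1CCC2)CC[C@H](C)[C@@H](O)/C(C)=C/[C@H](C)[C@@H](O[Si](C)(C)C(C)(C)C)[C@@H](OC)C[C@H](C)Cc1cc(NC(=O)/C(C)=C/I)cc(O[Si](C(C)C)(C(C)C)C(C)C)c1
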